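Ring C is assembled as a [4+2] union of the C3–C4–C4a–C8a unit of a 2-fluoroacetophenone (ring A) with the C2=O1 carbonyl of a ring B benzoate. The key step exploits the position of the C4 ketone: C3 is its α-carbon and C8a its ortho carbon, so a Claisen condensation forges C2–C3 and the diketonate oxygen then displaces fluoride at C8a (SNAr), forging O1–C8a and giving a flavone in one flask. C2 is deliberately kept sp2 through this hot, basic operation; the 2S centre is set afterwards by copper hydride-catalysed asymmetric conjugate reduction, and three MOM ethers are removed last. The precursor is a diprenylated, MOM-protected 2-fluoroacetophenone.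

Key step: step 5

Remark: flavonoid numbering (O1, C2, C3, C4, C4a, C5–C8, C8a, primed locants for ring B) is used for all intermediates. Which antipode of DTBM-SEGPHOS gives the 2S product cannot be assigned with certainty beforehand; the (S)-ligand is written, and its mirror image is to be used if a first run (chiral HPLC, CD) shows the 2R product.

Step 1
Reactants: 1 1-(2-fluoro-4-hydroxyphenyl)ethan-1-one
Product: 2 1-(3,5-dibromo-2-fluoro-4-hydroxyphenyl)ethan-1-one
Conditions: NBS (2.1 equiv), iPr2NH (10 mol %), CH2Cl2, 0 °C → rt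
Reagents that add atoms: N-bromosuccinimide, O=C1CCC(=O)N1Br
Why: Electrophilic aromatic bromination (amine-catalysed ortho-bromination of a phenol): the free OH directs both bromines to its two ortho positions, the para position being blocked by the acetyl group, and without acid or light the methyl ketone should stay untouched.

Step 2
Reactants: 2 1-(3,5-dibromo-2-fluoro-4-hydroxyphenyl)ethan-1-one
Product: 3 1-[3,5-dibromo-2-fluoro-4-(methoxymethoxy)phenyl]ethan-1-one
Conditions: NaH (1.1 equiv), MOMCl (1.2 equiv), DMF, 0 °C → rt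
Reagents that add atoms: chloromethyl methyl ether, COCCl
Why: Williamson ether synthesis on the acidic 2,6-dibromophenoxide; the MOM ether withstands strong base and hot DMF and prevents a phenoxide para to the ketone from shutting down the later SNAr.

Step 3
Reactants: 3 1-[3,5-dibromo-2-fluoro-4-(methoxymethoxy)phenyl]ethan-1-one; 4 tributyl(3-methylbut-2-en-1-yl)stannane (2.4 equiv)
Product: 5 1-[2-fluoro-4-(methoxymethoxy)-3,5-bis(3-methylbut-2-en-1-yl)phenyl]ethan-1-one
Conditions: Pd(PPh3)4 (10 mol %), DMF, 100 °C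
Reagents that add atoms: none
Why: Twofold Stille coupling, in which reductive elimination from the aryl–palladium–prenyl intermediate is expected at the unsubstituted CH2 terminus to give the linear prenyl groups, while the neutral conditions spare the C–F bond, the ketone and the MOM ether.

Step 4
Reactants: 6 methyl 2,4-dihydroxybenzoate
Product: 7 methyl 2,4-bis(methoxymethoxy)benzoate
Conditions: NaH (2.4 equiv), MOMCl (2.4 equiv), DMF, 0 °C → rt
Reagents that add atoms: chloromethyl methyl ether, COCCl
Why: Williamson ether synthesis on both phenoxides (NaH also breaks the hydrogen bond of the 2-OH to the ester), leaving the methyl ester as the acyl donor for the key step.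

Step 5
Reactants: 5 1-[2-fluoro-4-(methoxymethoxy)-3,5-bis(3-methylbut-2-en-1-yl)phenyl]ethan-1-one; 7 methyl 2,4-bis(methoxymethoxy)benzoate
Product: 9 2-[2,4-bis(methoxymethoxy)phenyl]-7-(methoxymethoxy)-6,8-bis(3-methylbut-2-en-1-yl)-4H-chromen-4-one (tris-MOM flavone), via 1,3-diketone 8 (not isolated)
Conditions: KHMDS (2.2 equiv), THF, −78 °C; add 7, −78 °C → rt; then DMF, 100 °C (same flask)
Reagents that add atoms: none
Why: Deprotonation of 5 gives the potassium enolate, whose carbon (C3) adds to the ester carbonyl of 7 (the future C2) and expels methoxide (Claisen condensation, C2–C3), the product being held as the stabilised diketonate of 8; on heating in DMF the enolate oxygen on C2 adds to C8a, which as the fluorine-bearing carbon ortho to the C4 ketone is a vinylogous acyl fluoride, and loss of fluoride from the Meisenheimer intermediate gives O1–C8a and the pyranone. The closest known reaction type is the one-pot acylation/SNAr synthesis of chromones and 4-quinolones from 2-fluoroaryl ketones. Ring C closes by a 6-endo-trig addition–elimination at C8a, the C8a=C4a–C4=O unit lying inside the new ring. No stereocentre is formed: C2 is kept sp2 on purpose, because a flavanone would open to the chalcone under these conditions. The step needs C- over O-acylation (secured by the thermodynamic diketonate sink and the non-enolisable ester) and attack at C8a by the diketonate oxygen, not by external methoxide (the anionic diketonate repels external anions while its own oxygen is held within reach); the prenyl and MOM groups are inert to amide base and hot DMF.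

Step 6
Reactants: 9 2-[2,4-bis(methoxymethoxy)phenyl]-7-(methoxymethoxy)-6,8-bis(3-methylbut-2-en-1-yl)-4H-chromen-4-one
Product: 11 (2S)-2-[2,4-bis(methoxymethoxy)phenyl]-7-(methoxymethoxy)-6,8-bis(3-methylbut-2-en-1-yl)-2,3-dihydro-4H-chromen-4-one, via silyl enol ether 10 (not isolated)
Conditions: Cu(OAc)2·H2O (5 mol %), (S)-DTBM-SEGPHOS (5.5 mol %), (EtO)2MeSiH (3 equiv), toluene, 0 °C → rt; then AcOH/H2O/THF, 0 °C
Reagents that add atoms: none
Why: Copper hydride-catalysed asymmetric conjugate reduction (1,4-hydrosilylation) as known for 2-substituted chromones: the bisphosphine-bound Cu–H delivers hydride to one enantiotopic face of C2 and so sets the 2S centre under ligand control, the enolate is trapped as silyl enol ether 10, which cannot ring-open, and mild acid hydrolysis protonates C3, while prenyl alkenes and MOM ethers are inert to CuH.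

Step 7
Reactants: 11 (2S)-2-[2,4-bis(methoxymethoxy)phenyl]-7-(methoxymethoxy)-6,8-bis(3-methylbut-2-en-1-yl)-2,3-dihydro-4H-chromen-4-one
Product: 12 (2S)-2-(2,4-dihydroxyphenyl)-7-hydroxy-6,8-bis(3-methylbut-2-en-1-yl)-2,3-dihydro-4H-chromen-4-one
Conditions: HCl (1.25 M in MeOH), MeOH/THF, 25–40 °C, stopped at full conversion
Reagents that add atoms: none
Why: Acid-catalysed acetal cleavage (methanolysis) of the three aryl MOM ethers; flavanones lose configuration mainly by base-mediated ring opening, so a short exposure to dilute methanolic HCl should leave C2 and the prenyl groups intact.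

Compound list
1 | 1-(2-fluoro-4-hydroxyphenyl)ethan-1-one | CC(=O)c1ccc(O)cc1F | starting material
2 | 1-(3,5-dibromo-2-fluoro-4-hydroxyphenyl)ethan-1-one | CC(=O)c1cc(Br)c(O)c(Br)c1F | intermediate
3 | 1-[3,5-dibromo-2-fluoro-4-(methoxymethoxy)phenyl]ethan-1-one | CC(=O)c1cc(Br)c(OCOC)c(Br)c1F | intermediate
4 | tributyl(3-methylbut-2-en-1-yl)stannane | CCCC[Sn](CCCC)(CCCC)CC=C(C)C | starting material
5 | 1-[2-fluoro-4-(methoxymethoxy)-3,5-bis(3-methylbut-2-en-1-yl)phenyl]ethan-1-one | CC(=O)c1cc(CC=C(C)C)c(OCOC)c(CC=C(C)C)c1F | intermediate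
6 | methyl 2,4-dihydroxybenzoate | COC(=O)c1ccc(O)cc1O | starting material
7 | methyl 2,4-bis(methoxymethoxy)benzoate | COC(=O)c1ccc(OCOC)cc1OCOC | intermediate
8 | 1-[2,4-bis(methoxymethoxy)phenyl]-3-[2-fluoro-4-(methoxymethoxy)-3,5-bis(3-methylbut-2-en-1-yl)phenyl]propane-1,3-dione (present in the flask as its potassium enolate) | CC(C)=CCc1cc(C(=O)CC(=O)c2ccc(OCOC)cc2OCOC)c(F)c(CC=C(C)C)c1OCOC | intermediate
9 | 2-[2,4-bis(methoxymethoxy)phenyl]-7-(methoxymethoxy)-6,8-bis(3-methylbut-2-en-1-yl)-4H-chromen-4-one | CC(C)=CCc1cc2c(c(CC=C(C)C)c1OCOC)OC(c1ccc(OCOC)cc1OCOC)=CC2=O | intermediate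
10 | (2S)-2-[2,4-bis(methoxymethoxy)phenyl]-4-{[diethoxy(methyl)silyl]oxy}-7-(methoxymethoxy)-6,8-bis(3-methylbut-2-en-1-yl)-2H-chromene | CC(C)=CCc1cc2c(c(CC=C(C)C)c1OCOC)O[C@H](c1ccc(OCOC)cc1OCOC)C=C2O[Si](C)(OCC)OCC | intermediate
11 | (2S)-2-[2,4-bis(methoxymethoxy)phenyl]-7-(methoxymethoxy)-6,8-bis(3-methylbut-2-en-1-yl)-2,3-dihydro-4H-chromen-4-one | CC(C)=CCc1cc2c(c(CC=C(C)C)c1OCOC)O[C@H](c1ccc(OCOC)cc1OCOC)CC2=O | intermediate
12 | (2S)-2-(2,4-dihydroxyphenyl)-7-hydroxy-6,8-bis(3-methylbut-2-en-1-yl)-2,3-dihydro-4H-chromen-4-one | CC(C)=CCc1cc2c(c(CC=C(C)C)c1O)O[C@H](c1ccc(O)cc1O)CC2=O | target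

Total steps: 7. Longest linear sequence: 6 steps (steps 1, 2, 3, 5, 6 and 7, from compound 1).

Steps most likely to fail

Step 6. Hydride transfer to the hindered, electron-rich C2 of the vinylogous ester may be sluggish, 1,2-reduction may compete, the ortho-substituted ring B may erode facial selectivity, and the copper enolate may undergo β-elimination with ring opening. The fallback sets out from 9 and comes back at 11. Non-selective conjugate reduction of 9 with L-Selectride (THF, −78 °C, cold AcOH quench) should give the racemic 2-[2,4-bis(methoxymethoxy)phenyl]-7-(methoxymethoxy)-6,8-bis(3-methylbut-2-en-1-yl)-2,3-dihydro-4H-chromen-4-one F1. Kinetic resolution of F1 by asymmetric transfer hydrogenation (RuCl(p-cymene)[(R,R)-TsDPEN], HCO2H/Et3N, EtOAc, rt, stopped near half conversion) is expected to reduce the 2R enantiomer to the cis alcohol (2R,4R)-2-[2,4-bis(methoxymethoxy)phenyl]-7-(methoxymethoxy)-6,8-bis(3-methylbut-2-en-1-yl)-3,4-dihydro-2H-chromen-4-ol F2. F2 is removed by chromatography, leaving the 2S ketone 11; the catalyst antipode is to be confirmed as for step 6.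

Step 5. C-acylation by the electron-rich, ortho-substituted ester may be incomplete, or the ring closure may stall because C8a is flanked by the C8 prenyl group and deactivated by the para alkoxy group, so that retro-Claisen cleavage takes over on heating. The fallback sets out from 5 and comes back at 9. Fluoride is first displaced by an external oxygen nucleophile (acetohydroxamic acid, K2CO3, DMSO, 80 °C; SNAr followed by Lossen-type release of the phenol) to give 1-[2-hydroxy-4-(methoxymethoxy)-3,5-bis(3-methylbut-2-en-1-yl)phenyl]ethan-1-one F3. Claisen condensation of F3 with ester 7 (LiHMDS, 3.3 equiv, THF, −78 °C → rt) should give 1-[2,4-bis(methoxymethoxy)phenyl]-3-[2-hydroxy-4-(methoxymethoxy)-3,5-bis(3-methylbut-2-en-1-yl)phenyl]propane-1,3-dione F4. Cyclodehydration of F4 (NaOAc, AcOH, 90 °C) then closes ring C through O1–C2 to give flavone 9.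

Step 7. Acid may erode the C2 configuration (reversible ionisation of the benzylic C2–O1 bond assisted by the 2,4-dioxygenated ring B, or ring opening to the chalcone), and the freed 7-OH may add to a neighbouring prenyl double bond. The fallback sets out from 9 and comes back at 12; it changes the protecting groups before the stereocentre exists.
- Methanolic HCl on the achiral flavone 9 should give 2-(2,4-dihydroxyphenyl)-7-hydroxy-6,8-bis(3-methylbut-2-en-1-yl)-4H-chromen-4-one F5.
- Silylation (TBSCl, imidazole, DMF, 40 °C) gives 2-[2,4-bis(tert-butyldimethylsilyloxy)phenyl]-7-(tert-butyldimethylsilyloxy)-6,8-bis(3-methylbut-2-en-1-yl)-4H-chromen-4-one F6.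
- The conditions of step 6 should give, through the silyl enol ether (2S)-2-[2,4-bis(tert-butyldimethylsilyloxy)phenyl]-7-(tert-butyldimethylsilyloxy)-4-{[diethoxy(methyl)silyl]oxy}-6,8-bis(3-methylbut-2-en-1-yl)-2H-chromene F7, the flavanone (2S)-2-[2,4-bis(tert-butyldimethylsilyloxy)phenyl]-7-(tert-butyldimethylsilyloxy)-6,8-bis(3-methylbut-2-en-1-yl)-2,3-dihydro-4H-chromen-4-one F8.
- Buffered fluoride (Et3N·3HF, THF, 0 °C → rt) then releases 12 without acid or base strong enough to affect C2.

Further compounds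
F1 | step 6 | racemic 2-[2,4-bis(methoxymethoxy)phenyl]-7-(methoxymethoxy)-6,8-bis(3-methylbut-2-en-1-yl)-2,3-dihydro-4H-chromen-4-one | CC(C)=CCc1cc2c(c(CC=C(C)C)c1OCOC)OC(c1ccc(OCOC)cc1OCOC)CC2=O
F2 | step 6 | (2R,4R)-2-[2,4-bis(methoxymethoxy)phenyl]-7-(methoxymethoxy)-6,8-bis(3-methylbut-2-en-1-yl)-3,4-dihydro-2H-chromen-4-ol | CC(C)=CCc1cc2c(c(CC=C(C)C)c1OCOC)O[C@@H](c1ccc(OCOC)cc1OCOC)C[C@H]2O
F3 | step 5 | 1-[2-hydroxy-4-(methoxymethoxy)-3,5-bis(3-methylbut-2-en-1-yl)phenyl]ethan-1-one | CC(=O)c1cc(CC=C(C)C)c(OCOC)c(CC=C(C)C)c1O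
F4 | step 5 | 1-[2,4-bis(methoxymethoxy)phenyl]-3-[2-hydroxy-4-(methoxymethoxy)-3,5-bis(3-methylbut-2-en-1-yl)phenyl]propane-1,3-dione | CC(C)=CCc1cc(C(=O)CC(=O)c2ccc(OCOC)cc2OCOC)c(O)c(CC=C(C)C)c1OCOC
F5 | step 7 | 2-(2,4-dihydroxyphenyl)-7-hydroxy-6,8-bis(3-methylbut-2-en-1-yl)-4H-chromen-4-one | CC(C)=CCc1cc2c(c(CC=C(C)C)c1O)OC(c1ccc(O)cc1O)=CC2=O
F6 | step 7 | 2-[2,4-bis(tert-butyldimethylsilyloxy)phenyl]-7-(tert-butyldimethylsilyloxy)-6,8-bis(3-methylbut-2-en-1-yl)-4H-chromen-4-one | CC(C)=CCc1cc2c(c(CC=C(C)C)c1O[Si](C)(C)C(C)(C)C)OC(c1ccc(O[Si](C)(C)C(C)(C)C)cc1O[Si](C)(C)C(C)(C)C)=CC2=O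
F7 | step 7 | (2S)-2-[2,4-bis(tert-butyldimethylsilyloxy)phenyl]-7-(tert-butyldimethylsilyloxy)-4-{[diethoxy(methyl)silyl]oxy}-6,8-bis(3-methylbut-2-en-1-yl)-2H-chromene | CC(C)=CCc1cc2c(c(CC=C(C)C)c1O[Si](C)(C)C(C)(C)C)O[C@H](c1ccc(O[Si](C)(C)C(C)(C)C)cc1O[Si](C)(C)C(C)(C)C)C=C2O[Si](C)(OCC)OCC
F8 | step 7 | (2S)-2-[2,4-bis(tert-butyldimethylsilyloxy)phenyl]-7-(tert-butyldimethylsilyloxy)-6,8-bis(3-methylbut-2-en-1-yl)-2,3-dihydro-4H-chromen-4-one | CC(C)=CCc1cc2c(c(CC=C(C)C)c1O[Si](C)(C)C(C)(C)C)O[C@H](c1ccc(O[Si](C)(C)C(C)(C)C)cc1O[Si](C)(C)C(C)(C)C)CC2=O
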